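**Retrosynthetic overview**

1. Numbering used throughout: ring A is the arene (C4a, C5–C8, C8a; OH on C8, CO2H on C6), ring B is C1–C4 (CH3 on C1, side chain on C4), and the side chain is C11(CH3)–C12–C13–C14–C15(CH3)–C16H2–O–acyl.
2. Last disconnection is C15–C16: a nickel-catalysed enantioconvergent sp3–sp3 coupling of a racemic C15 propargylic bromide (C13≡C14 alkyne) with (3-phenylpropanoyloxy)methylzinc iodide sets C15 and installs the whole ester; one final hydrogenation removes the alkyne and both benzyl groups.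
3. Enabling feature: C12–C14 are three functionality-free methylenes, so C13/C14 can be carried as an alkyne that makes C15 a stabilised propargylic radical site, and the acyl oxygen on C16 chelate-stabilises the C16 zinc reagent.
4. Core: C1 comes from Pd-catalysed asymmetric O-allylation of dimethyl 5-hydroxyisophthalate and aromatic Claisen chirality transfer (the flanked ester becomes C4, the free one the C6 acid); C4 and C11 are set together by one dual iridium/amine α-allylation of propanal; C12–C13 by triflate/acetylide alkylation.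
5. Ring order: ring A is bought; ring B is closed by ring-closing metathesis (C2=C3) and saturated with diimide.

Key step: step 18

Remark: in steps 2 and 9 the ligand antipodes named are those assumed to give the configurations drawn; if a test run shows the opposite sense of induction, the other antipode is used. In step 18 the sense of induction is assigned by a test run.

**Route**

Step 1
Reactants: 1 rac-(E)-pent-3-en-2-ol
Product: 2 rac-methyl (E)-pent-3-en-2-yl carbonate
Conditions: ClCO2Me, pyridine, CH2Cl2, 0 °C → rt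
Reagents that add atoms: methyl chloroformate, COC(=O)Cl
Why: Acylation of the secondary allylic alcohol with a chloroformate gives the mixed carbonate needed as an ionisable leaving group; the racemate is wanted, so no stereocenter is controlled.

Step 2
Reactants: 3 dimethyl 5-hydroxyisophthalate; 2 rac-methyl (E)-pent-3-en-2-yl carbonate
Product: 4 dimethyl 5-{[(2S,3E)-pent-3-en-2-yl]oxy}isophthalate
Conditions: Pd2(dba)3·CHCl3 (1 mol %), (1S,2S)-N,N'-bis[2-(diphenylphosphino)benzoyl]cyclohexane-1,2-diamine (3 mol %), CH2Cl2, rt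
Reagents that add atoms: none
Why: Pd-catalysed asymmetric allylic etherification (Tsuji–Trost type): both enantiomers of 2 ionise to the same syn,syn-1,3-dimethylallyl palladium complex, and the chiral bisphosphine steers the acidic phenol to one of its two enantiotopic termini, which sets the ether carbon as S with the E alkene kept.

Step 3
Reactants: 4 dimethyl 5-{[(2S,3E)-pent-3-en-2-yl]oxy}isophthalate
Product: 5 dimethyl 5-hydroxy-4-[(2R,3E)-pent-3-en-2-yl]isophthalate
Conditions: Eu(fod)3 (10 mol %), CHCl3, 50 °C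
Reagents that add atoms: none
Why: Aromatic Claisen rearrangement through a chair transition state with the allylic methyl equatorial transfers the C–O chirality suprafacially to the new benzylic carbon (future C1, R) and gives the E-propenyl group; the two ortho positions are equivalent by symmetry, so there is no regiochemical question.

Step 4
Reactants: 5 dimethyl 5-hydroxy-4-[(2R,3E)-pent-3-en-2-yl]isophthalate
Product: 6 3-hydroxy-5-(methoxycarbonyl)-4-[(2R,3E)-pent-3-en-2-yl]benzoic acid
Conditions: LiOH·H2O (2.2 equiv), THF/H2O, 0 °C → rt; then 1 M HCl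
Reagents that add atoms: lithium hydroxide, [Li+].[OH-]
Why: Saponification should discriminate the two esters sterically, because the ester flanked by the new sec-alkyl group is shielded and hydroxide attacks the unhindered ester (future C6 carboxyl).

Step 5
Reactants: 6 3-hydroxy-5-(methoxycarbonyl)-4-[(2R,3E)-pent-3-en-2-yl]benzoic acid
Product: 7 3-hydroxy-5-(hydroxymethyl)-4-[(2R,3E)-pent-3-en-2-yl]benzoic acid
Conditions: LiBH4 (4 equiv), THF/MeOH, 0 → 50 °C; then aq. HCl to pH 3
Reagents that add atoms: none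
Why: Chemoselective borohydride reduction: LiBH4 reduces the remaining methyl ester while the lithium carboxylate and phenoxide are inert, giving the benzylic alcohol carbon that becomes C4.

Step 6
Reactants: 7 3-hydroxy-5-(hydroxymethyl)-4-[(2R,3E)-pent-3-en-2-yl]benzoic acid
Product: 8 benzyl 3-(benzyloxy)-5-(hydroxymethyl)-4-[(2R,3E)-pent-3-en-2-yl]benzoate
Conditions: BnBr (2.3 equiv), K2CO3, DMF, rt
Reagents that add atoms: benzyl bromide, BrCc1ccccc1
Why: Williamson-type O-alkylation under carbonate base benzylates the phenoxide and the carboxylate but not the un-ionised benzylic alcohol, installing the two groups that the final hydrogenolysis removes.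

Step 7
Reactants: 8 benzyl 3-(benzyloxy)-5-(hydroxymethyl)-4-[(2R,3E)-pent-3-en-2-yl]benzoate
Product: 9 benzyl 3-(benzyloxy)-5-formyl-4-[(2R,3E)-pent-3-en-2-yl]benzoate
Conditions: MnO2 (excess), CH2Cl2, rt
Reagents that add atoms: none
Why: MnO2 oxidation is selective for benzylic alcohols, stops at the aldehyde and leaves the alkene and the C1 stereocenter untouched.

Step 8
Reactants: 9 benzyl 3-(benzyloxy)-5-formyl-4-[(2R,3E)-pent-3-en-2-yl]benzoate
Product: 10 benzyl 3-(benzyloxy)-5-(1-hydroxyprop-2-en-1-yl)-4-[(2R,3E)-pent-3-en-2-yl]benzoate (both carbinol epimers)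
Conditions: CH2=CHMgBr (1.2 equiv), THF, −78 °C; aq. NH4Cl
Reagents that add atoms: vinylmagnesium bromide, C=C[Mg]Br
Why: Grignard 1,2-addition to the aldehyde is much faster than to the benzyl ester at −78 °C, and the new carbinol center need not be controlled because it is ionised in step 9.

Step 9
Reactants: 10 benzyl 3-(benzyloxy)-5-(1-hydroxyprop-2-en-1-yl)-4-[(2R,3E)-pent-3-en-2-yl]benzoate; 11 propanal
Product: 13 benzyl 3-(benzyloxy)-5-[(2R,3S)-1-hydroxy-2-methylpent-4-en-3-yl]-4-[(2R,3E)-pent-3-en-2-yl]benzoate, via aldehyde 12 (not isolated)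
Conditions: [Ir(cod)Cl]2 (3 mol %), (R)-N-(dinaphtho[2,1-d:1',2'-f][1,3,2]dioxaphosphepin-4-yl)dibenz[b,f]azepine (12 mol %), (S)-2-{bis[3,5-bis(trifluoromethyl)phenyl][(trimethylsilyl)oxy]methyl}pyrrolidine (15 mol %), (MeO)2P(O)OH, ClCH2CH2Cl, 25 °C; then NaBH4, MeOH, 0 °C
Reagents that add atoms: none
Why: Dual iridium/amine-catalysed stereodivergent α-allylation of a linear aldehyde: the iridium–(phosphoramidite, olefin) complex ionises either carbinol epimer to one allyl-iridium species and controls attack at its branched terminus (C4), the prolinol silyl ether enamine of propanal controls the α-face (C11), so both centers are set in one event by catalyst control, and NaBH4 reduces the epimerisable aldehyde in the same flask.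

Step 10
Reactants: 13 benzyl 3-(benzyloxy)-5-[(2R,3S)-1-hydroxy-2-methylpent-4-en-3-yl]-4-[(2R,3E)-pent-3-en-2-yl]benzoate
Product: 14 benzyl (5R,8S)-4-(benzyloxy)-8-[(2R)-1-hydroxypropan-2-yl]-5-methyl-5,8-dihydronaphthalene-2-carboxylate
Conditions: second-generation Grubbs catalyst RuCl2(=CHPh)(PCy3)(H2IMes) (5 mol %), CH2Cl2 (0.01 M), 40 °C
Reagents that add atoms: none
Why: Ring-closing metathesis of the ortho-placed vinyl and propenyl groups closes six-membered ring B with loss of propene and touches neither benzylic stereocenter.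

Step 11
Reactants: 14 benzyl (5R,8S)-4-(benzyloxy)-8-[(2R)-1-hydroxypropan-2-yl]-5-methyl-5,8-dihydronaphthalene-2-carboxylate
Product: 15 benzyl (5R,8S)-4-(benzyloxy)-8-[(2R)-1-hydroxypropan-2-yl]-5-methyl-5,6,7,8-tetrahydronaphthalene-2-carboxylate
Conditions: 2-nitrobenzenesulfonyl hydrazide (5 equiv), Et3N, CH2Cl2, rt
Reagents that add atoms: none
Why: Diimide reduction is a concerted syn transfer of H2 that cannot move the double bond into conjugation, so the doubly activated centers C1 and C4 keep their configuration and the benzyl groups survive.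

Step 12
Reactants: 16 rac-but-3-yn-2-ol
Product: 17 rac-(but-3-yn-2-yloxy)(tert-butyl)dimethylsilane
Conditions: t-BuMe2SiCl, imidazole, DMF, rt
Reagents that add atoms: tert-butyldimethylsilyl chloride, CC(C)(C)[Si](C)(C)Cl
Why: Standard imidazole-promoted silylation masks the propargylic OH for the acetylide chemistry; racemic material is used on purpose.

Step 13
Reactants: 15 benzyl (5R,8S)-4-(benzyloxy)-8-[(2R)-1-hydroxypropan-2-yl]-5-methyl-5,6,7,8-tetrahydronaphthalene-2-carboxylate; 17 rac-(but-3-yn-2-yloxy)(tert-butyl)dimethylsilane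
Product: 20 benzyl (5R,8S)-4-(benzyloxy)-8-[(2S)-6-{[tert-butyl(dimethyl)silyl]oxy}hept-4-yn-2-yl]-5-methyl-5,6,7,8-tetrahydronaphthalene-2-carboxylate (both C15 epimers), via lithium acetylide 18 (not isolated), via triflate 19 (not isolated)
Conditions: 15: Tf2O, 2,6-lutidine, CH2Cl2, −78 °C (crude triflate); 17: n-BuLi, THF, −78 °C; combined, DMPU, −78 → −20 °C
Reagents that add atoms: none
Why: SN2 alkylation of a lithium acetylide by a primary triflate forms C12–C13 at low temperature, where the triflate should react far faster than the benzyl ester, and C11 (beta to the reacting carbon) is not touched.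

Step 14
Reactants: 20 benzyl (5R,8S)-4-(benzyloxy)-8-[(2S)-6-{[tert-butyl(dimethyl)silyl]oxy}hept-4-yn-2-yl]-5-methyl-5,6,7,8-tetrahydronaphthalene-2-carboxylate
Product: 21 benzyl (5R,8S)-4-(benzyloxy)-8-[(2S)-6-hydroxyhept-4-yn-2-yl]-5-methyl-5,6,7,8-tetrahydronaphthalene-2-carboxylate (both C15 epimers)
Conditions: Bu4NF, AcOH, THF, 0 °C → rt
Reagents that add atoms: none
Why: Fluoride-mediated desilylation buffered with acetic acid frees the propargylic alcohol without cleaving the benzyl ester.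

Step 15
Reactants: 21 benzyl (5R,8S)-4-(benzyloxy)-8-[(2S)-6-hydroxyhept-4-yn-2-yl]-5-methyl-5,6,7,8-tetrahydronaphthalene-2-carboxylate
Product: 22 benzyl (5R,8S)-4-(benzyloxy)-8-[(2S)-6-bromohept-4-yn-2-yl]-5-methyl-5,6,7,8-tetrahydronaphthalene-2-carboxylate (both C15 epimers)
Conditions: CBr4, PPh3, CH2Cl2, 0 °C
Reagents that add atoms: carbon tetrabromide, BrC(Br)(Br)Br
Why: Appel bromination converts the secondary propargylic alcohol into the bromide under neutral conditions, and its configuration is irrelevant because step 18 is stereoconvergent.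

Step 16
Reactants: 23 3-phenylpropanoic acid
Product: 24 chloromethyl 3-phenylpropanoate
Conditions: ClCH2OSO2Cl, NaHCO3, Bu4NHSO4 (cat.), CH2Cl2/H2O, rt
Reagents that add atoms: chloromethyl chlorosulfate, ClCOS(=O)(=O)Cl
Why: Phase-transfer O-alkylation of the carboxylate displaces the chlorosulfate group selectively and gives the chloromethyl ester.

Step 17
Reactants: 24 chloromethyl 3-phenylpropanoate
Product: 25 iodomethyl 3-phenylpropanoate
Conditions: NaI, acetone, rt, dark
Reagents that add atoms: sodium iodide, [Na+].[I-]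
Why: Finkelstein halide exchange, driven by precipitation of NaCl, gives the iodide needed for zinc insertion.

Step 18
Reactants: 22 benzyl (5R,8S)-4-(benzyloxy)-8-[(2S)-6-bromohept-4-yn-2-yl]-5-methyl-5,6,7,8-tetrahydronaphthalene-2-carboxylate; 25 iodomethyl 3-phenylpropanoate
Product: 27 benzyl (5R,8S)-4-(benzyloxy)-5-methyl-8-[(2S,6R)-6-methyl-7-(3-phenylpropanoyloxy)hept-4-yn-2-yl]-5,6,7,8-tetrahydronaphthalene-2-carboxylate, via zinc reagent 26 (not isolated)
Conditions: 25: Zn dust (BrCH2CH2Br, Me3SiCl activation), THF, 15 °C; then 22, NiCl2·glyme (10 mol %), chiral 2,6-bis(4-isopropyl-4,5-dihydrooxazol-2-yl)pyridine (13 mol %, the enantiomer that gives the C15 configuration drawn), DMA/THF, −10 °C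
Reagents that add atoms: none
Why: Proposed new method: zinc inserts into the C–I bond of 25 to give the carbonyl-chelated zinc reagent 26, which transmetalates to the pybox-bound nickel, while a monovalent nickel species abstracts bromine from 22 to give a planar propargyl radical at C15 (both epimers converge) that is captured by the chiral alkylnickel complex, and reductive elimination from trivalent nickel forms the C15–C16 bond. The closest known reaction type is the nickel/pybox-catalysed enantioconvergent Negishi coupling of racemic secondary propargylic and allylic halides with organozinc halides; new is only the α-acyloxymethylzinc partner, a reagent class known from copper- and palladium-mediated couplings. No ring is closed. The single new stereocenter C15 (R) is set by the chiral ligand on nickel in the radical-capture/reductive-elimination step, because the radical has lost the configuration of 22 and the nearest resident center (C11) lies four bonds away across the linear alkyne. The step needs propargyl over allenyl coupling and tolerance of the benzyl ester: the methyl-bearing sp3 terminus is the less hindered end of the radical and the site of bond formation in the known couplings, and organozinc halides do not add to esters. In one operation the step forms C15–C16, sets C15 and delivers the complete 3-phenylpropanoate from a racemic precursor.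

Step 19
Reactants: 27 benzyl (5R,8S)-4-(benzyloxy)-5-methyl-8-[(2S,6R)-6-methyl-7-(3-phenylpropanoyloxy)hept-4-yn-2-yl]-5,6,7,8-tetrahydronaphthalene-2-carboxylate
Product: 28 (5R,8S)-4-hydroxy-5-methyl-8-[(2S,6R)-6-methyl-7-(3-phenylpropanoyloxy)heptan-2-yl]-5,6,7,8-tetrahydronaphthalene-2-carboxylic acid (target)
Conditions: H2 (1 atm), 5% Pt/C, EtOAc, rt; then Pd(OH)2/C added, H2 (1 atm), EtOAc/EtOH, rt
Reagents that add atoms: none
Why: Heterogeneous hydrogenation first saturates the alkyne on platinum, which isomerises intermediate alkenes less than palladium so that C15 and C11 should not be scrambled, and then hydrogenolyses the benzyl ether and benzyl ester on Pd(OH)2/C while the alkyl 3-phenylpropanoate is inert.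

**Compound list**

1 | rac-(E)-pent-3-en-2-ol | C/C=C/C(C)O | starting material
2 | rac-methyl (E)-pent-3-en-2-yl carbonate | C/C=C/C(C)OC(=O)OC | intermediate
3 | dimethyl 5-hydroxyisophthalate | COC(=O)c1cc(O)cc(C(=O)OC)c1 | starting material
4 | dimethyl 5-{[(2S,3E)-pent-3-en-2-yl]oxy}isophthalate | C/C=C/[C@H](C)Oc1cc(C(=O)OC)cc(C(=O)OC)c1 | intermediate
5 | dimethyl 5-hydroxy-4-[(2R,3E)-pent-3-en-2-yl]isophthalate | C/C=C/[C@@H](C)c1c(O)cc(C(=O)OC)cc1C(=O)OC | intermediate
6 | 3-hydroxy-5-(methoxycarbonyl)-4-[(2R,3E)-pent-3-en-2-yl]benzoic acid | C/C=C/[C@@H](C)c1c(O)cc(C(=O)O)cc1C(=O)OC | intermediate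
7 | 3-hydroxy-5-(hydroxymethyl)-4-[(2R,3E)-pent-3-en-2-yl]benzoic acid | C/C=C/[C@@H](C)c1c(O)cc(C(=O)O)cc1CO | intermediate
8 | benzyl 3-(benzyloxy)-5-(hydroxymethyl)-4-[(2R,3E)-pent-3-en-2-yl]benzoate | C/C=C/[C@@H](C)c1c(OCc2ccccc2)cc(C(=O)OCc2ccccc2)cc1CO | intermediate
9 | benzyl 3-(benzyloxy)-5-formyl-4-[(2R,3E)-pent-3-en-2-yl]benzoate | C/C=C/[C@@H](C)c1c(OCc2ccccc2)cc(C(=O)OCc2ccccc2)cc1C=O | intermediate
10 | benzyl 3-(benzyloxy)-5-(1-hydroxyprop-2-en-1-yl)-4-[(2R,3E)-pent-3-en-2-yl]benzoate (both carbinol epimers) | C/C=C/[C@@H](C)c1c(OCc2ccccc2)cc(C(=O)OCc2ccccc2)cc1C(O)C=C | intermediate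
11 | propanal | CCC=O | starting material
12 | benzyl 3-(benzyloxy)-5-[(2R,3S)-2-methyl-1-oxopent-4-en-3-yl]-4-[(2R,3E)-pent-3-en-2-yl]benzoate | C/C=C/[C@@H](C)c1c(OCc2ccccc2)cc(C(=O)OCc2ccccc2)cc1[C@@H](C=C)[C@@H](C)C=O | intermediate
13 | benzyl 3-(benzyloxy)-5-[(2R,3S)-1-hydroxy-2-methylpent-4-en-3-yl]-4-[(2R,3E)-pent-3-en-2-yl]benzoate | C/C=C/[C@@H](C)c1c(OCc2ccccc2)cc(C(=O)OCc2ccccc2)cc1[C@@H](C=C)[C@@H](C)CO | intermediate
14 | benzyl (5R,8S)-4-(benzyloxy)-8-[(2R)-1-hydroxypropan-2-yl]-5-methyl-5,8-dihydronaphthalene-2-carboxylate | C[C@@H]1C=C[C@@H]([C@@H](C)CO)c2cc(C(=O)OCc3ccccc3)cc(OCc3ccccc3)c21 | intermediate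
15 | benzyl (5R,8S)-4-(benzyloxy)-8-[(2R)-1-hydroxypropan-2-yl]-5-methyl-5,6,7,8-tetrahydronaphthalene-2-carboxylate | C[C@@H]1CC[C@@H]([C@@H](C)CO)c2cc(C(=O)OCc3ccccc3)cc(OCc3ccccc3)c21 | intermediate
16 | rac-but-3-yn-2-ol | C#CC(C)O | starting material
17 | rac-(but-3-yn-2-yloxy)(tert-butyl)dimethylsilane | C#CC(C)O[Si](C)(C)C(C)(C)C | intermediate
18 | lithium acetylide of 17 | [Li]C#CC(C)O[Si](C)(C)C(C)(C)C | intermediate
19 | benzyl (5R,8S)-4-(benzyloxy)-5-methyl-8-[(2R)-1-{[(trifluoromethyl)sulfonyl]oxy}propan-2-yl]-5,6,7,8-tetrahydronaphthalene-2-carboxylate | C[C@@H]1CC[C@@H]([C@@H](C)COS(=O)(=O)C(F)(F)F)c2cc(C(=O)OCc3ccccc3)cc(OCc3ccccc3)c21 | intermediate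
20 | benzyl (5R,8S)-4-(benzyloxy)-8-[(2S)-6-{[tert-butyl(dimethyl)silyl]oxy}hept-4-yn-2-yl]-5-methyl-5,6,7,8-tetrahydronaphthalene-2-carboxylate (both C15 epimers) | C[C@@H]1CC[C@@H]([C@@H](C)CC#CC(C)O[Si](C)(C)C(C)(C)C)c2cc(C(=O)OCc3ccccc3)cc(OCc3ccccc3)c21 | intermediate
21 | benzyl (5R,8S)-4-(benzyloxy)-8-[(2S)-6-hydroxyhept-4-yn-2-yl]-5-methyl-5,6,7,8-tetrahydronaphthalene-2-carboxylate (both C15 epimers) | C[C@@H]1CC[C@@H]([C@@H](C)CC#CC(C)O)c2cc(C(=O)OCc3ccccc3)cc(OCc3ccccc3)c21 | intermediate
22 | benzyl (5R,8S)-4-(benzyloxy)-8-[(2S)-6-bromohept-4-yn-2-yl]-5-methyl-5,6,7,8-tetrahydronaphthalene-2-carboxylate (both C15 epimers) | C[C@@H]1CC[C@@H]([C@@H](C)CC#CC(C)Br)c2cc(C(=O)OCc3ccccc3)cc(OCc3ccccc3)c21 | intermediate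
23 | 3-phenylpropanoic acid | OC(=O)CCc1ccccc1 | starting material
24 | chloromethyl 3-phenylpropanoate | ClCOC(=O)CCc1ccccc1 | intermediate
25 | iodomethyl 3-phenylpropanoate | ICOC(=O)CCc1ccccc1 | intermediate
26 | [(3-phenylpropanoyl)oxy]methylzinc iodide | I[Zn]COC(=O)CCc1ccccc1 | intermediate
27 | benzyl (5R,8S)-4-(benzyloxy)-5-methyl-8-[(2S,6R)-6-methyl-7-(3-phenylpropanoyloxy)hept-4-yn-2-yl]-5,6,7,8-tetrahydronaphthalene-2-carboxylate | C[C@@H]1CC[C@@H]([C@@H](C)CC#C[C@@H](C)COC(=O)CCc3ccccc3)c2cc(C(=O)OCc3ccccc3)cc(OCc3ccccc3)c21 | intermediate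
28 | (5R,8S)-4-hydroxy-5-methyl-8-[(2S,6R)-6-methyl-7-(3-phenylpropanoyloxy)heptan-2-yl]-5,6,7,8-tetrahydronaphthalene-2-carboxylic acid | C[C@H](CCC[C@H](C)[C@@H]1CC[C@@H](C)c2c(O)cc(C(=O)O)cc21)COC(=O)CCc1ccccc1 | target

**Step count and risks**

Total step count: 19. Longest linear sequence: 16 steps (steps 1–11, 13–15, 18, 19).

Most likely to fail, 1: step 18. Transmetalation of the chelated, weakly nucleophilic zinc reagent may be slower than reduction or dimerisation of the propargyl radical. The ligand may also fail to differentiate the two faces of the C15 radical, or coupling at the allenyl terminus may intrude. The fallback uses known chemistry, buys C15 instead of making it, sets out from 15 and comes back at 27. Commercial methyl (S)-3-hydroxy-2-methylpropanoate would be silylated (t-BuPh2SiCl, imidazole, DMF) to methyl (S)-3-[(tert-butyldiphenylsilyl)oxy]-2-methylpropanoate F1. Reduction (i-Bu2AlH, CH2Cl2, −78 °C) would give (S)-3-[(tert-butyldiphenylsilyl)oxy]-2-methylpropanal F2. Ohira–Bestmann homologation (dimethyl (1-diazo-2-oxopropyl)phosphonate, K2CO3, MeOH, 0 °C) would give (R)-tert-butyl[(2-methylbut-3-yn-1-yl)oxy]diphenylsilane F3. Deprotonation (n-BuLi, THF, −78 °C) would give the lithium acetylide of F3 F4, which would be alkylated with triflate 19, made from 15 as in step 13, to give benzyl (5R,8S)-4-(benzyloxy)-8-[(2S,6R)-7-[(tert-butyldiphenylsilyl)oxy]-6-methylhept-4-yn-2-yl]-5-methyl-5,6,7,8-tetrahydronaphthalene-2-carboxylate F5. Desilylation (Bu4NF, AcOH, THF) would free benzyl (5R,8S)-4-(benzyloxy)-8-[(2S,6R)-7-hydroxy-6-methylhept-4-yn-2-yl]-5-methyl-5,6,7,8-tetrahydronaphthalene-2-carboxylate F6. Acylation with 3-phenylpropanoyl chloride (pyridine, CH2Cl2, 0 °C) would give 27, which continues with step 19.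

Most likely to fail, 2: step 9. Ionisation of the ortho-substituted carbinol may be slow, the two catalysts may be mismatched with the resident C1 center, or the allyl cation equivalent may cyclise onto the neighbouring propenyl group; each would erode facial selectivity at C4 or C11. The fallback replaces catalyst control by 1,3-chirality transfer in an Ireland–Claisen rearrangement, sets out from 9 and comes back at 14. Wittig reaction of 9 with 1-(triphenylphosphoranylidene)propan-2-one would give benzyl 3-(benzyloxy)-5-[(1E)-3-oxobut-1-en-1-yl]-4-[(2R,3E)-pent-3-en-2-yl]benzoate F7. Corey–Bakshi–Shibata reduction ((S)-2-methyl-CBS-oxazaborolidine, catecholborane, toluene, −78 °C) would give benzyl 3-(benzyloxy)-5-[(1E,3R)-3-hydroxybut-1-en-1-yl]-4-[(2R,3E)-pent-3-en-2-yl]benzoate F8. Acylation (propanoyl chloride, pyridine) would give benzyl 3-(benzyloxy)-5-[(1E,3R)-3-(propanoyloxy)but-1-en-1-yl]-4-[(2R,3E)-pent-3-en-2-yl]benzoate F9. Enolisation in the presence of DMPU and silylation (LiN(i-Pr)2, Me3SiCl, THF/DMPU, −78 °C) would give the (Z)-O-trimethylsilyl ketene acetal of F9 F10. On warming, this should rearrange through a chair transition state (carbinol methyl equatorial) to trimethylsilyl (2R,3S,4E)-3-{3-(benzyloxy)-5-[(benzyloxy)carbonyl]-2-[(2R,3E)-pent-3-en-2-yl]phenyl}-2-methylhex-4-enoate F11, hydrolysed on work-up to (2R,3S,4E)-3-{3-(benzyloxy)-5-[(benzyloxy)carbonyl]-2-[(2R,3E)-pent-3-en-2-yl]phenyl}-2-methylhex-4-enoic acid F12. Reduction of the acid (BH3·SMe2, THF, 0 °C; acids are reduced faster than internal alkenes are hydroborated) would give benzyl 3-(benzyloxy)-5-[(2R,3S,4E)-1-hydroxy-2-methylhex-4-en-3-yl]-4-[(2R,3E)-pent-3-en-2-yl]benzoate F13. Ring-closing metathesis of F13 under the conditions of step 10 would give 14 with loss of but-2-ene.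

Most likely to fail, 3: step 13. The lithium acetylide may add to the benzyl ester carbonyl, or elimination of the β-branched triflate may compete with substitution. The fallback replaces the strongly basic SN2 by a metal-catalysed sp3–sp coupling under carbonate base, sets out from 15 and comes back at 20. Alcohol 15 would be converted (I2, PPh3, imidazole, CH2Cl2) to benzyl (5R,8S)-4-(benzyloxy)-8-[(2R)-1-iodopropan-2-yl]-5-methyl-5,6,7,8-tetrahydronaphthalene-2-carboxylate F14. F14 would be coupled with alkyne 17 in an alkyl Sonogashira reaction ([Pd(π-allyl)Cl]2, 1,3-bis(1-adamantyl)imidazolium chloride, CuI, Cs2CO3, DMF/Et2O, 45 °C) to give 20.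

**Further compounds**

F1 | step 18 | methyl (S)-3-[(tert-butyldiphenylsilyl)oxy]-2-methylpropanoate | COC(=O)[C@@H](C)CO[Si](c1ccccc1)(c1ccccc1)C(C)(C)C
F2 | step 18 | (S)-3-[(tert-butyldiphenylsilyl)oxy]-2-methylpropanal | O=C[C@@H](C)CO[Si](c1ccccc1)(c1ccccc1)C(C)(C)C
F3 | step 18 | (R)-tert-butyl[(2-methylbut-3-yn-1-yl)oxy]diphenylsilane | C#C[C@@H](C)CO[Si](c1ccccc1)(c1ccccc1)C(C)(C)C
F4 | step 18 | lithium acetylide of F3 | [Li]C#C[C@@H](C)CO[Si](c1ccccc1)(c1ccccc1)C(C)(C)C
F5 | step 18 | benzyl (5R,8S)-4-(benzyloxy)-8-[(2S,6R)-7-[(tert-butyldiphenylsilyl)oxy]-6-methylhept-4-yn-2-yl]-5-methyl-5,6,7,8-tetrahydronaphthalene-2-carboxylate | C[C@@H]1CC[C@@H]([C@@H](C)CC#C[C@@H](C)CO[Si](c3ccccc3)(c3ccccc3)C(C)(C)C)c2cc(C(=O)OCc3ccccc3)cc(OCc3ccccc3)c21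
F6 | step 18 | benzyl (5R,8S)-4-(benzyloxy)-8-[(2S,6R)-7-hydroxy-6-methylhept-4-yn-2-yl]-5-methyl-5,6,7,8-tetrahydronaphthalene-2-carboxylate | C[C@@H]1CC[C@@H]([C@@H](C)CC#C[C@@H](C)CO)c2cc(C(=O)OCc3ccccc3)cc(OCc3ccccc3)c21
F7 | step 9 | benzyl 3-(benzyloxy)-5-[(1E)-3-oxobut-1-en-1-yl]-4-[(2R,3E)-pent-3-en-2-yl]benzoate | C/C=C/[C@@H](C)c1c(OCc2ccccc2)cc(C(=O)OCc2ccccc2)cc1/C=C/C(C)=O
F8 | step 9 | benzyl 3-(benzyloxy)-5-[(1E,3R)-3-hydroxybut-1-en-1-yl]-4-[(2R,3E)-pent-3-en-2-yl]benzoate | C/C=C/[C@@H](C)c1c(OCc2ccccc2)cc(C(=O)OCc2ccccc2)cc1/C=C/[C@@H](C)O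
F9 | step 9 | benzyl 3-(benzyloxy)-5-[(1E,3R)-3-(propanoyloxy)but-1-en-1-yl]-4-[(2R,3E)-pent-3-en-2-yl]benzoate | C/C=C/[C@@H](C)c1c(OCc2ccccc2)cc(C(=O)OCc2ccccc2)cc1/C=C/[C@@H](C)OC(=O)CC
F10 | step 9 | (Z)-O-trimethylsilyl ketene acetal of F9 | C/C=C/[C@@H](C)c1c(OCc2ccccc2)cc(C(=O)OCc2ccccc2)cc1/C=C/[C@@H](C)O/C(O[Si](C)(C)C)=C/C
F11 | step 9 | trimethylsilyl (2R,3S,4E)-3-{3-(benzyloxy)-5-[(benzyloxy)carbonyl]-2-[(2R,3E)-pent-3-en-2-yl]phenyl}-2-methylhex-4-enoate | C/C=C/[C@@H](C)c1c(OCc2ccccc2)cc(C(=O)OCc2ccccc2)cc1[C@@H](/C=C/C)[C@@H](C)C(=O)O[Si](C)(C)C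
F12 | step 9 | (2R,3S,4E)-3-{3-(benzyloxy)-5-[(benzyloxy)carbonyl]-2-[(2R,3E)-pent-3-en-2-yl]phenyl}-2-methylhex-4-enoic acid | C/C=C/[C@@H](C)c1c(OCc2ccccc2)cc(C(=O)OCc2ccccc2)cc1[C@@H](/C=C/C)[C@@H](C)C(=O)O
F13 | step 9 | benzyl 3-(benzyloxy)-5-[(2R,3S,4E)-1-hydroxy-2-methylhex-4-en-3-yl]-4-[(2R,3E)-pent-3-en-2-yl]benzoate | C/C=C/[C@@H](C)c1c(OCc2ccccc2)cc(C(=O)OCc2ccccc2)cc1[C@@H](/C=C/C)[C@@H](C)CO
F14 | step 13 | benzyl (5R,8S)-4-(benzyloxy)-8-[(2R)-1-iodopropan-2-yl]-5-methyl-5,6,7,8-tetrahydronaphthalene-2-carboxylate | C[C@@H]1CC[C@@H]([C@@H](C)CI)c2cc(C(=O)OCc3ccccc3)cc(OCc3ccccc3)c21
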